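**Retrosynthetic overview**

1. Numbering: C1(Me)=C2–C3=C4(iPr)–C5(OAr)–C6–C7(Me)(OH)–C8–C9–C10. The strategy rests on the conjugated (1E,3Z)-diene C1=C2–C3=C4 inside the ten-membered ring: an E,Z-diene in such a ring is what conrotatory opening of a cis-fused bicyclo[6.2.0]dec-9-ene must give.
2. Target ⇐ C5 acylation and deacetylation ⇐ chelation-controlled reduction of the C5 ketone ⇐ dienone 26 ⇐ 4π opening of the C1–C4 bond of cyclobutenyl ketone 25.
3. 25 ⇐ zinc unmasking of a vicinal dichloride ⇐ eight-membered ring by metathesis at C9=C10, then hydrogenation ⇐ diene ketone 22.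
4. 22 ⇐ C5–C6 bond from sulfone carbanion 8 (C6–C9; C7 from (R)-2-methylglycidol) and cyclobutane aldehyde 18.
5. 18 ⇐ [2+2] photoadduct 15 of butenolide 13 and (Z)-1,2-dichloroethene. Ring order: four-membered (step 7), eight-membered (step 14), ten-membered by ring expansion (step 17).

Key step: step 17

Assumption: compounds 15–25 are carried as mixtures of the two cis-fusion diastereomers (racemic cyclobutane joined to enantiopure C7) and of chloride epimers, because steps 16 and 17 erase every one of these centres; each SMILES shows one representative.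

**Route**

Step 1
Reactants: 1 (R)-2-methylglycidol; 2 vinylmagnesium bromide
Product: 3 (S)-2-methylpent-4-ene-1,2-diol
Conditions: 2 (3 equiv), CuI (10 mol%), THF, −30 → 0 °C; aq NH4Cl
Reagents that add atoms: vinylmagnesium bromide (2), C=C[Mg]Br
Why: Copper-catalysed SN2 opening of the epoxide by the Grignard reagent at the unsubstituted CH2 terminus breaks no bond to the tertiary carbinol carbon (future C7), so its configuration is retained and the descriptor changes from R to S only through the priority switch.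

Step 2
Reactants: 3 (S)-2-methylpent-4-ene-1,2-diol
Product: 4 (S)-2-hydroxy-2-methylpent-4-en-1-yl 4-methylbenzenesulfonate
Conditions: TsCl (1.1 equiv), Et3N (1.5 equiv), Bu2SnO (2 mol%), CH2Cl2, 0 °C
Reagents that add atoms: 4-toluenesulfonyl chloride, Cc1ccc(cc1)S(Cl)(=O)=O
Why: Tin-acetal-catalysed O-sulfonylation is selective for the primary hydroxyl of the 1,2-diol, the tertiary hydroxyl being unreactive, and no stereocentre is touched.

Step 3
Reactants: 4 (S)-2-hydroxy-2-methylpent-4-en-1-yl 4-methylbenzenesulfonate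
Product: 6 (S)-2-methyl-1-(phenylthio)pent-4-en-2-ol, via (S)-2-allyl-2-methyloxirane 5 (not isolated)
Conditions: PhSH (1.3 equiv), K2CO3 (2.5 equiv), MeOH (degassed), 0 °C → rt
Reagents that add atoms: thiophenol, Sc1ccccc1
Why: Intramolecular Williamson closure of the hydroxy tosylate to the terminal epoxide is followed by thiolate SN2 opening at its CH2 carbon, the C7–O bond staying intact so that configuration is retained.

Step 4
Reactants: 6 (S)-2-methyl-1-(phenylthio)pent-4-en-2-ol
Product: 7 (S)-2-methyl-1-(phenylsulfonyl)pent-4-en-2-ol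
Conditions: 30% H2O2 (3 equiv), (NH4)6Mo7O24·4H2O (5 mol%), EtOH, 0 °C → rt
Reagents that add atoms: hydrogen peroxide, OO
Why: Molybdate-catalysed peroxide oxidation of the sulfide to the sulfone is chemoselective over the isolated terminal alkene.

Step 5
Reactants: 7 (S)-2-methyl-1-(phenylsulfonyl)pent-4-en-2-ol
Product: 8 (S)-triethyl{[2-methyl-1-(phenylsulfonyl)pent-4-en-2-yl]oxy}silane
Conditions: TESOTf (1.5 equiv), 2,6-lutidine (2.5 equiv), CH2Cl2, −78 → 0 °C
Reagents that add atoms: triethylsilyl trifluoromethanesulfonate, CC[Si](CC)(CC)OS(=O)(=O)C(F)(F)F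
Why: Silylation of the hindered tertiary alcohol with a silyl triflate and a non-nucleophilic base gives an ether that blocks retro-aldol cleavage and dehydration in all later β-oxygenated ketone stages.

Step 6
Reactants: 9 but-2-yn-1-ol; 10 isopropylmagnesium chloride
Product: 13 4-isopropyl-3-methylfuran-2(5H)-one, via alkenylmagnesium chloride alkoxide 11 (not isolated), via (Z)-hydroxy acid 12 (not isolated)
Conditions: 10 (3 equiv), CuI (10 mol%), THF, 0 °C → rt; CO2 (g), −20 °C → rt; 2 M HCl
Reagents that add atoms: isopropylmagnesium chloride (10), CC(C)[Mg]Cl; carbon dioxide, O=C=O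
Why: Copper-catalysed anti-carbomagnesiation of the propargylic alkoxide places isopropyl on the alkyne carbon next to CH2O and magnesium on the methyl-bearing carbon cis to CH2O, so carboxylation and acid lactonisation give the butenolide with its carbonyl (future C10) on the methyl-bearing carbon (future C1) without regiochemical ambiguity.

Step 7
Reactants: 13 4-isopropyl-3-methylfuran-2(5H)-one; 14 (Z)-1,2-dichloroethene
Product: 15 rac-cis-6,7-dichloro-5-isopropyl-1-methyl-3-oxabicyclo[3.2.0]heptan-2-one
Conditions: hν (medium-pressure Hg lamp, Pyrex), 14 (20 equiv), acetone, −20 °C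
Reagents that add atoms: (Z)-1,2-dichloroethene (14), Cl/C=C\Cl
Why: Triplet-sensitised enone–alkene [2+2] photocycloaddition of the butenolide sets the quaternary carbons C1 and C4 as a racemic cis pair because the five-membered lactone can only be cis-fused, and the vicinal dichloride serves as a masked cyclobutene whose chloride configurations are immaterial.

Step 8
Reactants: 15 rac-cis-6,7-dichloro-5-isopropyl-1-methyl-3-oxabicyclo[3.2.0]heptan-2-one
Product: 16 rac-cis-6,7-dichloro-5-isopropyl-1-methyl-3-oxabicyclo[3.2.0]heptan-2-ol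
Conditions: iBu2AlH (DIBAL-H, 1.2 equiv), CH2Cl2, −78 °C; aq potassium sodium tartrate
Reagents that add atoms: none
Why: Partial reduction of the lactone to the lactol stops at the tetrahedral aluminium hemiacetal at low temperature.

Step 9
Reactants: 16 rac-cis-6,7-dichloro-5-isopropyl-1-methyl-3-oxabicyclo[3.2.0]heptan-2-ol
Product: 17 rac-(cis-3,4-dichloro-1-isopropyl-2-methyl-2-vinylcyclobutyl)methanol
Conditions: Ph3PCH3Br (3 equiv), KN(SiMe3)2 (2.9 equiv), THF, 0 °C → rt
Reagents that add atoms: methyltriphenylphosphonium bromide, C[P+](c1ccccc1)(c1ccccc1)c1ccccc1.[Br-]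
Why: Wittig methylenation of the lactol through its open hydroxy-aldehyde form turns C10 into the vinyl CH and frees the C5 hydroxymethyl group, which differentiates the two former carbonyl positions.

Step 10
Reactants: 17 rac-(cis-3,4-dichloro-1-isopropyl-2-methyl-2-vinylcyclobutyl)methanol
Product: 18 rac-cis-3,4-dichloro-1-isopropyl-2-methyl-2-vinylcyclobutane-1-carbaldehyde
Conditions: Dess–Martin periodinane (1.5 equiv), CH2Cl2, 0 °C → rt
Reagents that add atoms: none
Why: Dess–Martin oxidation converts the neopentyl primary alcohol into the non-enolisable C5 aldehyde.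

Step 11
Reactants: 18 rac-cis-3,4-dichloro-1-isopropyl-2-methyl-2-vinylcyclobutane-1-carbaldehyde; 8 (S)-triethyl{[2-methyl-1-(phenylsulfonyl)pent-4-en-2-yl]oxy}silane
Product: 20 (3S)-1-(cis-3,4-dichloro-1-isopropyl-2-methyl-2-vinylcyclobutyl)-3-methyl-2-(phenylsulfonyl)-3-(triethylsilyloxy)hex-5-en-1-ol, via lithiated sulfone 19 (not isolated)
Conditions: 8 (1.3 equiv), nBuLi (1.25 equiv), THF, −78 °C; then 18, −78 → −50 °C; AcOH, −78 °C
Reagents that add atoms: none
Why: Addition of the α-sulfonyl carbanion to the aldehyde (first stage of a Julia-type coupling) forms the C5–C6 bond, low temperature suppressing β-elimination of the silanolate, and the new C5 and C6 stereocentres are left uncontrolled because steps 12 and 13 erase them.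

Step 12
Reactants: 20 the β-hydroxy sulfone
Product: 21 (3S)-1-(cis-3,4-dichloro-1-isopropyl-2-methyl-2-vinylcyclobutyl)-3-methyl-2-(phenylsulfonyl)-3-(triethylsilyloxy)hex-5-en-1-one
Conditions: Dess–Martin periodinane (2 equiv), CH2Cl2, rt
Reagents that add atoms: none
Why: Dess–Martin oxidation of the hindered β-hydroxy sulfone gives the β-keto sulfone and removes the C5 stereocentre.

Step 13
Reactants: 21 the β-keto sulfone
Product: 22 (3S)-1-(cis-3,4-dichloro-1-isopropyl-2-methyl-2-vinylcyclobutyl)-3-methyl-3-(triethylsilyloxy)hex-5-en-1-one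
Conditions: SmI2 (3 equiv), THF/MeOH (10:1), −78 °C
Reagents that add atoms: none
Why: Reductive desulfonylation of the β-keto sulfone by electron transfer from SmI2 gives a samarium enolate that methanol protonates at −78 °C before it can expel the β-silyloxy group, and alkyl chlorides are inert to SmI2 in the absence of HMPA.

Step 14
Reactants: 22 the diene ketone
Product: 23 (2Z,5S)-9,10-dichloro-8-isopropyl-1,5-dimethyl-5-(triethylsilyloxy)-cis-bicyclo[6.2.0]dec-2-en-7-one
Conditions: second-generation Grubbs catalyst RuCl2(=CHPh)(PCy3)(H2IMes) (10 mol%), PhMe (2 mM), 80 °C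
Reagents that add atoms: none
Why: Ring-closing olefin metathesis closes the eight-membered ring at C9=C10 (necessarily Z), the two arms being held cis on the cyclobutane and the quaternary carbons C1, C4 and C7 biasing the chain towards cyclisation.

Step 15
Reactants: 23 the bicyclic alkene
Product: 24 (5S)-9,10-dichloro-8-isopropyl-1,5-dimethyl-5-(triethylsilyloxy)-cis-bicyclo[6.2.0]decan-7-one
Conditions: H2 (1 atm), 10% Pd/C, EtOAc, rt
Reagents that add atoms: none
Why: Heterogeneous catalytic hydrogenation saturates the cis-disubstituted ring alkene while secondary alkyl chlorides, the hindered ketone and the silyl ether are stable under neutral conditions.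

Step 16
Reactants: 24 the saturated dichloride
Product: 25 (5S)-8-isopropyl-1,5-dimethyl-5-(triethylsilyloxy)-cis-bicyclo[6.2.0]dec-9-en-7-one
Conditions: Zn dust (activated, 10 equiv), EtOH, 50 °C, ultrasound
Reagents that add atoms: none
Why: Zinc-mediated reductive 1,2-elimination of the vicinal dichloride unveils the cyclobutene only after every step that a second alkene or a monocyclic 3-acylcyclobutene would not have survived.

Step 17
Reactants: 25 (5S)-8-isopropyl-1,5-dimethyl-5-(triethylsilyloxy)-cis-bicyclo[6.2.0]dec-9-en-7-one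
Product: 26 (2Z,4E,9S)-2-isopropyl-5,9-dimethyl-9-(triethylsilyloxy)cyclodeca-2,4-dien-1-one
Conditions: PhMe (0.01 M, degassed), BHT (2 mol%), 90 °C, dark
Reagents that add atoms: none
Why: Thermal conrotatory 4π electrocyclic ring opening breaks the strained C1–C4 σ bond and creates the C1=C2 and C3=C4 π bonds, the closest known reactions being the opening of cis-bicyclo[6.2.0]dec-9-ene to (E,Z)-cyclodeca-1,3-diene and the acceptor-controlled openings of 3-acylcyclobutenes. The ten-membered ring is not closed by cyclisation but arises by ring expansion, the cleaved bond being the one shared by the four- and eight-membered rings. No stereocentre is formed; C1 and C4 become sp2, so both fusion diastereomers of 25 converge on one product and only C7 carries stereochemical information. Because the ring bonds at C1 and C4 are cis, conrotation must turn one inward and one outward and can only give an E,Z-diene; the step needs the sense in which the C5 acyl group (with the C1 methyl) turns inward and isopropyl and C10 turn outward, which gives 3Z and 1E. This sense should be secured by the acceptor C5 carbonyl, whose π* orbital stabilises inward rotation, set against the alternative that would force the two bulkier donor groups (isopropyl and the C10 methylene) inward; a Lewis acid on the carbonyl (ZnI2) would reinforce the preference if needed. The carbonyl also lowers the barrier and leaves no hydrogen on C5 for a later 1,5-shift.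

Step 18
Reactants: 26 the silyl-protected dienone
Product: 27 (2Z,4E,9S)-9-hydroxy-2-isopropyl-5,9-dimethylcyclodeca-2,4-dien-1-one
Conditions: HF·pyridine, pyridine, THF, 0 °C
Reagents that add atoms: none
Why: Fluoride-mediated cleavage of the silyl ether under buffered, non-basic conditions avoids retro-aldol fragmentation of the tertiary β-hydroxy ketone.

Step 19
Reactants: 27 the hydroxy dienone
Product: 29 (1S,2Z,4E,9S)-2-isopropyl-5,9-dimethylcyclodeca-2,4-diene-1,9-diol, via diethylboron chelate 28 (not isolated)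
Conditions: Et2BOMe (1.2 equiv), THF/MeOH (4:1), −78 °C; NaBH4 (1.2 equiv), −78 °C; AcOH, then MeOH co-evaporation
Reagents that add atoms: none
Why: Narasaka–Prasad reduction, in which external hydride attacks (1,2-mode) the six-membered boron chelate between the C7 oxygen and the C5 carbonyl on the face leading to the chair with C4 and C8 equatorial, should set C5 as S, syn to the C7 hydroxyl along the ring.

Step 20
Reactants: 29 the diol; 30 4-acetoxybenzoyl chloride
Product: 31 (1S,2Z,4E,9S)-9-hydroxy-2-isopropyl-5,9-dimethylcyclodeca-2,4-dien-1-yl 4-acetoxybenzoate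
Conditions: 30 (1.2 equiv), pyridine (3 equiv), DMAP (10 mol%), CH2Cl2, 0 °C
Reagents that add atoms: 4-acetoxybenzoyl chloride (30), CC(=O)Oc1ccc(cc1)C(Cl)=O
Why: DMAP-catalysed acylation by the acid chloride is selective for the secondary C5 hydroxyl because the tertiary C7 hydroxyl is too hindered to be acylated, and no stereocentre is affected.

Step 21
Reactants: 31 the acetoxybenzoate
Product: 32 (1S,2Z,4E,9S)-9-hydroxy-2-isopropyl-5,9-dimethylcyclodeca-2,4-dien-1-yl 4-hydroxybenzoate (CNP0130127.1)
Conditions: K2CO3 (0.3 equiv), MeOH, 0 °C; aq NH4Cl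
Reagents that add atoms: none
Why: Base-catalysed methanolysis (transesterification) cleaves the activated aryl acetate much faster than the hindered secondary alkyl benzoate and releases the phenol.

**Compound list**

1 | (R)-2-methylglycidol | OC[C@]1(C)CO1 | starting material
2 | vinylmagnesium bromide | C=C[Mg]Br | starting material
3 | (S)-2-methylpent-4-ene-1,2-diol | C=CC[C@](C)(O)CO | intermediate
4 | (S)-2-hydroxy-2-methylpent-4-en-1-yl 4-methylbenzenesulfonate | C=CC[C@](C)(O)COS(=O)(=O)c1ccc(C)cc1 | intermediate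
5 | (S)-2-allyl-2-methyloxirane (not isolated) | C=CC[C@@]1(C)CO1 | intermediate
6 | (S)-2-methyl-1-(phenylthio)pent-4-en-2-ol | C=CC[C@](C)(O)CSc1ccccc1 | intermediate
7 | (S)-2-methyl-1-(phenylsulfonyl)pent-4-en-2-ol | C=CC[C@](C)(O)CS(=O)(=O)c1ccccc1 | intermediate
8 | (S)-triethyl{[2-methyl-1-(phenylsulfonyl)pent-4-en-2-yl]oxy}silane | C=CC[C@](C)(O[Si](CC)(CC)CC)CS(=O)(=O)c1ccccc1 | intermediate
9 | but-2-yn-1-ol | CC#CCO | starting material
10 | isopropylmagnesium chloride | CC(C)[Mg]Cl | starting material
11 | alkenylmagnesium chloride alkoxide from anti-carbomagnesiation (not isolated) | CC(C)/C(CO[Mg]Cl)=C(\C)[Mg]Cl | intermediate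
12 | (Z)-3-(hydroxymethyl)-2,4-dimethylpent-2-enoic acid (not isolated) | CC(C)/C(CO)=C(\C)C(=O)O | intermediate
13 | 4-isopropyl-3-methylfuran-2(5H)-one | CC1=C(C(C)C)COC1=O | intermediate
14 | (Z)-1,2-dichloroethene | Cl/C=C\Cl | starting material
15 | rac-cis-6,7-dichloro-5-isopropyl-1-methyl-3-oxabicyclo[3.2.0]heptan-2-one (chloride epimers) | O=C1OC[C@@]2(C(C)C)C(Cl)C(Cl)[C@@]12C | intermediate
16 | rac-cis-6,7-dichloro-5-isopropyl-1-methyl-3-oxabicyclo[3.2.0]heptan-2-ol (lactol) | OC1OC[C@@]2(C(C)C)C(Cl)C(Cl)[C@@]12C | intermediate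
17 | rac-(cis-3,4-dichloro-1-isopropyl-2-methyl-2-vinylcyclobutyl)methanol (isopropyl and methyl cis) | OC[C@@]1(C(C)C)C(Cl)C(Cl)[C@@]1(C)C=C | intermediate
18 | rac-cis-3,4-dichloro-1-isopropyl-2-methyl-2-vinylcyclobutane-1-carbaldehyde | O=C[C@@]1(C(C)C)C(Cl)C(Cl)[C@@]1(C)C=C | intermediate
19 | lithiated sulfone, 8 metalated at the sulfonyl-bearing carbon (not isolated) | [Li]C(S(=O)(=O)c1ccccc1)[C@@](C)(O[Si](CC)(CC)CC)CC=C | intermediate
20 | (3S)-1-(cis-3,4-dichloro-1-isopropyl-2-methyl-2-vinylcyclobutyl)-3-methyl-2-(phenylsulfonyl)-3-(triethylsilyloxy)hex-5-en-1-ol | OC(C(S(=O)(=O)c1ccccc1)[C@@](C)(O[Si](CC)(CC)CC)CC=C)[C@@]1(C(C)C)C(Cl)C(Cl)[C@@]1(C)C=C | intermediate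
21 | (3S)-1-(cis-3,4-dichloro-1-isopropyl-2-methyl-2-vinylcyclobutyl)-3-methyl-2-(phenylsulfonyl)-3-(triethylsilyloxy)hex-5-en-1-one | O=C(C(S(=O)(=O)c1ccccc1)[C@@](C)(O[Si](CC)(CC)CC)CC=C)[C@@]1(C(C)C)C(Cl)C(Cl)[C@@]1(C)C=C | intermediate
22 | (3S)-1-(cis-3,4-dichloro-1-isopropyl-2-methyl-2-vinylcyclobutyl)-3-methyl-3-(triethylsilyloxy)hex-5-en-1-one | O=C(C[C@@](C)(O[Si](CC)(CC)CC)CC=C)[C@@]1(C(C)C)C(Cl)C(Cl)[C@@]1(C)C=C | intermediate
23 | (2Z,5S)-9,10-dichloro-8-isopropyl-1,5-dimethyl-5-(triethylsilyloxy)-cis-bicyclo[6.2.0]dec-2-en-7-one | C[C@@]12C(Cl)C(Cl)[C@]1(C(C)C)C(=O)C[C@@](C)(O[Si](CC)(CC)CC)C/C=C\2 | intermediate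
24 | (5S)-9,10-dichloro-8-isopropyl-1,5-dimethyl-5-(triethylsilyloxy)-cis-bicyclo[6.2.0]decan-7-one | C[C@@]12C(Cl)C(Cl)[C@]1(C(C)C)C(=O)C[C@@](C)(O[Si](CC)(CC)CC)CCC2 | intermediate
25 | (5S)-8-isopropyl-1,5-dimethyl-5-(triethylsilyloxy)-cis-bicyclo[6.2.0]dec-9-en-7-one (both cis-fusion diastereomers) | C[C@@]12C=C[C@]1(C(C)C)C(=O)C[C@@](C)(O[Si](CC)(CC)CC)CCC2 | intermediate
26 | (2Z,4E,9S)-2-isopropyl-5,9-dimethyl-9-(triethylsilyloxy)cyclodeca-2,4-dien-1-one | C/C1=C\C=C(\C(C)C)C(=O)C[C@@](C)(O[Si](CC)(CC)CC)CCC1 | intermediate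
27 | (2Z,4E,9S)-9-hydroxy-2-isopropyl-5,9-dimethylcyclodeca-2,4-dien-1-one | C/C1=C\C=C(\C(C)C)C(=O)C[C@@](C)(O)CCC1 | intermediate
28 | diethylboron chelate of 27, O-diethylboryl derivative of the C7 hydroxyl (not isolated) | C/C1=C\C=C(\C(C)C)C(=O)C[C@@](C)(OB(CC)CC)CCC1 | intermediate
29 | (1S,2Z,4E,9S)-2-isopropyl-5,9-dimethylcyclodeca-2,4-diene-1,9-diol | C/C1=C\C=C(\C(C)C)[C@@H](O)C[C@@](C)(O)CCC1 | intermediate
30 | 4-acetoxybenzoyl chloride | CC(=O)Oc1ccc(cc1)C(Cl)=O | starting material
31 | (1S,2Z,4E,9S)-9-hydroxy-2-isopropyl-5,9-dimethylcyclodeca-2,4-dien-1-yl 4-acetoxybenzoate | C/C1=C\C=C(\C(C)C)[C@@H](OC(=O)c2ccc(OC(C)=O)cc2)C[C@@](C)(O)CCC1 | intermediate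
32 | (1S,2Z,4E,9S)-9-hydroxy-2-isopropyl-5,9-dimethylcyclodeca-2,4-dien-1-yl 4-hydroxybenzoate | C/C1=C\C=C(\C(C)C)[C@@H](OC(=O)c2ccc(O)cc2)C[C@@](C)(O)CCC1 | target

**Step count and risks**

Total steps: 21. Longest linear sequence: 16 steps (steps 6–21 from but-2-yn-1-ol). The sulfone branch (steps 1–5) joins at step 11 and is equally long.

Steps most likely to fail:

1. Step 17. Conrotation could run in the opposite sense, with isopropyl and C10 turning inward, and give the (1Z,3E) ring isomer. The temperature needed for opening could also let the strained Z-dienone drift, by reversible oxa-6π closure to a 2H-pyran or by hydrogen shifts, so that alkene geometry is eroded. The fallback sets out from 25 and returns at 27. Buffered HF·pyridine removes the silyl ether of 25 to give the free β-hydroxy ketone (5S)-5-hydroxy-8-isopropyl-1,5-dimethyl-cis-bicyclo[6.2.0]dec-9-en-7-one F1. Its C7 hydroxyl hydrogen-bonds to the C5 carbonyl in a six-membered ring. This internal acid activation of the acyl group is the intramolecular counterpart of the acid-complexed 3-acylcyclobutene openings, where inward rotation of the acyl group is favoured more strongly and the barrier is lower. F1 would therefore be opened in a non-polar solvent at a lower temperature and give hydroxy dienone 27 directly, which continues with step 19.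

2. Step 14. The ruthenium carbene formed at the unhindered allyl terminus may dimerise or oligomerise by cross-metathesis faster than it engages the neopentyl vinyl group across a medium ring. The fallback closes the ring at C5–C6 by carbanion addition instead; it sets out from 8 and 16 and returns at 24.
 - Ozonolysis of 8 with NaBH4 work-up gives (S)-3-methyl-4-(phenylsulfonyl)-3-(triethylsilyloxy)butan-1-ol F2, in which the carbinol carbon is C9.
 - Iodination (I2, PPh3, imidazole) gives (S)-triethyl{[4-iodo-2-methyl-1-(phenylsulfonyl)butan-2-yl]oxy}silane F3, and heating with PPh3 gives (S)-[3-methyl-4-(phenylsulfonyl)-3-(triethylsilyloxy)butyl]triphenylphosphonium iodide F4.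
 - Wittig reaction of lactol 16 with F4 and KN(SiMe3)2 forms the C9=C10 bond intermolecularly and gives the Z-alkenol [cis-3,4-dichloro-1-isopropyl-2-methyl-2-((1Z,4S)-4-methyl-5-(phenylsulfonyl)-4-(triethylsilyloxy)pent-1-en-1-yl)cyclobutyl]methanol F5.
 - Hydrogenation (H2, Pd/C) gives the saturated alcohol [cis-3,4-dichloro-1-isopropyl-2-methyl-2-((4S)-4-methyl-5-(phenylsulfonyl)-4-(triethylsilyloxy)pentyl)cyclobutyl]methanol F6, and Dess–Martin oxidation gives the corresponding C5 aldehyde, cis-3,4-dichloro-1-isopropyl-2-methyl-2-((4S)-4-methyl-5-(phenylsulfonyl)-4-(triethylsilyloxy)pentyl)cyclobutane-1-carbaldehyde F7.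
 - Deprotonation of the sulfone (KN(SiMe3)2, THF, −78 °C, high dilution) closes the eight-membered ring by intramolecular carbanion addition to the non-enolisable aldehyde and gives (5S)-9,10-dichloro-7-hydroxy-8-isopropyl-1,5-dimethyl-6-(phenylsulfonyl)-5-(triethylsilyloxy)-cis-bicyclo[6.2.0]decane F8.
 - Dess–Martin oxidation gives (5S)-9,10-dichloro-8-isopropyl-1,5-dimethyl-6-(phenylsulfonyl)-5-(triethylsilyloxy)-cis-bicyclo[6.2.0]decan-7-one F9, and SmI2 desulfonylation gives 24, which continues with step 16.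

3. Step 19. Hydride may be delivered to the wrong face of the chelated ketone, because the conformation of the ten-membered ring rather than the boron chelate may decide which carbonyl face is exposed; the C5 epimer would then predominate. The fallback sets out from 27 and returns at 31. The same reduction then gives (1R,2Z,4E,9S)-2-isopropyl-5,9-dimethylcyclodeca-2,4-diene-1,9-diol F10. Instead of reversing the facial bias, F10 is esterified under Mitsunobu conditions (4-acetoxybenzoic acid, PPh3, diisopropyl azodicarboxylate, THF, 0 °C). This inverts C5 and installs the ester in one operation, the tertiary hydroxyl being inert, and gives 31, which continues with step 21.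

**Further compounds**

F1 | step 17 | (5S)-5-hydroxy-8-isopropyl-1,5-dimethyl-cis-bicyclo[6.2.0]dec-9-en-7-one | C[C@@]12C=C[C@]1(C(C)C)C(=O)C[C@@](C)(O)CCC2
F2 | step 14 | (S)-3-methyl-4-(phenylsulfonyl)-3-(triethylsilyloxy)butan-1-ol | OCC[C@](C)(O[Si](CC)(CC)CC)CS(=O)(=O)c1ccccc1
F3 | step 14 | (S)-triethyl{[4-iodo-2-methyl-1-(phenylsulfonyl)butan-2-yl]oxy}silane | ICC[C@](C)(O[Si](CC)(CC)CC)CS(=O)(=O)c1ccccc1
F4 | step 14 | (S)-[3-methyl-4-(phenylsulfonyl)-3-(triethylsilyloxy)butyl]triphenylphosphonium iodide | [I-].c1ccccc1[P+](c1ccccc1)(c1ccccc1)CC[C@](C)(O[Si](CC)(CC)CC)CS(=O)(=O)c1ccccc1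
F5 | step 14 | [cis-3,4-dichloro-1-isopropyl-2-methyl-2-((1Z,4S)-4-methyl-5-(phenylsulfonyl)-4-(triethylsilyloxy)pent-1-en-1-yl)cyclobutyl]methanol | OC[C@@]1(C(C)C)C(Cl)C(Cl)[C@@]1(C)/C=C\C[C@](C)(O[Si](CC)(CC)CC)CS(=O)(=O)c1ccccc1
F6 | step 14 | [cis-3,4-dichloro-1-isopropyl-2-methyl-2-((4S)-4-methyl-5-(phenylsulfonyl)-4-(triethylsilyloxy)pentyl)cyclobutyl]methanol | OC[C@@]1(C(C)C)C(Cl)C(Cl)[C@@]1(C)CCC[C@](C)(O[Si](CC)(CC)CC)CS(=O)(=O)c1ccccc1
F7 | step 14 | cis-3,4-dichloro-1-isopropyl-2-methyl-2-((4S)-4-methyl-5-(phenylsulfonyl)-4-(triethylsilyloxy)pentyl)cyclobutane-1-carbaldehyde | O=C[C@@]1(C(C)C)C(Cl)C(Cl)[C@@]1(C)CCC[C@](C)(O[Si](CC)(CC)CC)CS(=O)(=O)c1ccccc1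
F8 | step 14 | (5S)-9,10-dichloro-7-hydroxy-8-isopropyl-1,5-dimethyl-6-(phenylsulfonyl)-5-(triethylsilyloxy)-cis-bicyclo[6.2.0]decane | C[C@@]12C(Cl)C(Cl)[C@]1(C(C)C)C(O)C(S(=O)(=O)c3ccccc3)[C@@](C)(O[Si](CC)(CC)CC)CCC2
F9 | step 14 | (5S)-9,10-dichloro-8-isopropyl-1,5-dimethyl-6-(phenylsulfonyl)-5-(triethylsilyloxy)-cis-bicyclo[6.2.0]decan-7-one | C[C@@]12C(Cl)C(Cl)[C@]1(C(C)C)C(=O)C(S(=O)(=O)c3ccccc3)[C@@](C)(O[Si](CC)(CC)CC)CCC2
F10 | step 19 | (1R,2Z,4E,9S)-2-isopropyl-5,9-dimethylcyclodeca-2,4-diene-1,9-diol | C/C1=C\C=C(\C(C)C)[C@H](O)C[C@@](C)(O)CCC1
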